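5 questions hang on 4 flasks that differ in how the charge goes in: which gives most target, and how much target each holds at 10 min.

the same everywhere: starting material 18 mM
- grey: reagent 18 mM; second substrate 36 mM; run made earlier
- red: reagent 25 mM; second substrate 36 mM; run made earlier
- violet: reagent 40 mM; second substrate 36 mM; run made earlier
- amber: reagent 18 mM; second substrate 54 mM; run made earlier
- spring: reagent 18.0 mM (fed, over 8.0 min); second substrate 36.0 mM; all else is in the flask from the start; the feed brings no volume worth counting; time 10 min
- autumn: reagent 18.0 mM; second substrate 36.0 mM (in portions, 2, over 8.0 min); first portion at the start, last at 8.0 min; time 10 min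
- noon: reagent 18.0 mM; second substrate 36.0 mM; everything together at the start; time 10 min
- winter: reagent 18.0 mM; second substrate 36.0 mM (fed, over 8.0 min); all else is in the flask from the start; the feed brings no volume worth counting; time 10 min

| run | time / min | target / % | starting material / % |
|---|---|---|---|
| grey | 1.00 | 12.2 | 88.8 |
| grey | 2.00 | 14.8 | 86.0 |
| grey | 3.00 | 15.8 | 84.1 |
| grey | 4.00 | 15.5 | 84.7 |
| grey | 5.00 | 15.7 | 84.7 |
| grey | 6.00 | 15.2 | 85.3 |
| red | 0.500 | 9.5 | 89.9 |
| red | 1.50 | 15.4 | 84.2 |
| red | 3.00 | 18.2 | 82.0 |
| red | 4.00 | 16.9 | 81.8 |
| red | 6.00 | 15.4 | 83.3 |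
| red | 8.00 | 15.3 | 84.5 |
| violet | 0.500 | 13.6 | 86.6 |
| violet | 1.50 | 19.2 | 80.2 |
| violet | 3.00 | 20.5 | 78.6 |
| violet | 4.00 | 20.3 | 79.0 |
| violet | 6.00 | 18.3 | 81.4 |
| violet | 8.00 | 17.4 | 82.1 |
| amber | 0.667 | 9.2 | 90.8 |
| amber | 1.33 | 11.8 | 87.5 |
| amber | 2.50 | 14.7 | 85.1 |
| amber | 4.00 | 15.2 | 84.9 |
| amber | 8.00 | 13.6 | 86.5 |

(standard deviation of a reading: 0.5 percentage points)

* the best flask by amount of target, in percent of the starting material charged; "all alike" if 1.5 percentage points covers them all (spring / autumn / noon / winter / all alike)
* amount of target at the end, in percent of the starting material charged, spring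
* amount of target at the end, in percent of the starting material charged, autumn
* amount of target at the end, in percent of the starting material charged, noon
* amount of target at the end, in percent of the starting material charged, winter



The ledger opens on grey, with 18 mM of reagent charged. The first entry is target at its peak reading, 2.84 mM, or 15.8 % of the charge. The second entry is second substrate: amber, with 54 mM in place of 36 mM, peaks at 15.2 % against grey's 15.8 %, about one scatter apart, so this entry reads small. The remaining 15.2 mM is unaccounted for, yet grey's target stops rising by 3.00 min with 84.1 % of starting material still there.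

This reckoning books that remainder, unbound reagent apart, to an unseen loss that goes with the square of [reagent], set against a capture linear in [reagent]. Each mole of reagent then reaches target with the share crossover/(crossover + [reagent]), and at fixed starting material the peak reckons to grow with the logarithm of the charge. The crossover, the [reagent] at which the loss takes reagent as fast as target does, reads from grey to violet as 1.06 mM. Red then reckons to 17.7 % against 18.2 % read.

Spring's feed is 2.25 mM min⁻¹. The pseudo-first-order capture constant, read from violet's first reading, is 0.122 min⁻¹. With feed balancing both exits, spring's [reagent] reckons to about 3.92 mM, so its share reckons to 21.3 %, larger than grey's, and spring reckons to 21.3 %. Autumn and winter move second substrate, the small entry, so this reckoning keeps them with noon, near amber's 13.6 % at 8.00 min, a reading later than grey's last at the same charge of reagent.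

The forecast differs: it names winter at 15 %, with spring 14.8 %, autumn 14.9 % and noon 13.2 %, and holds that “Feeding the reagent gives a similar result”.

The flasks give spring as best: spring 20.9 %, autumn 13.0 %, noon 12.8 %, winter 13.0 %.

    starting material + reagent ⇌ target (K = 97.0 M⁻¹, k = 0.230 M⁻¹ s⁻¹)
    second substrate + reagent ⇌ second product (K = 20.0 M⁻¹, k = 0.0120 M⁻¹ s⁻¹)
    2 reagent → homo dimer (k = 0.820 M⁻¹ s⁻¹)

Taking away the step from reagent to homo dimer turns the spring-minus-noon difference from 8.1 percentage points to −3.1 points, the largest single effect on that difference. Spring's reagent stood at 3.93 mM at 5.00 min, which with the crossover of 1.06 mM gives a share of 21.2 %. Spring fed 28.1 mM of reagent over the same 8.0 min reckons to a [reagent] of 5.01 mM, a share of 17.5 % and a gain of 6 points; its answer moved by 5 percentage points.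

All runs come from a simulation on assumed constants, and the scatter is random.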